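- The ratio of free catalyst charged to starting material lost per minute reads 6.58 min in the midnight run over the first 8.4 min; this time per turn, one charged catalyst for one starting material, is the turnover time, and it is the number to watch.

| flask | starting material | partner | free catalyst | time |
|---|---|---|---|---|
| midnight | 250 mM | 500 mM | 25.0 mM |  |
| dusk | 130 mM | 380 mM | 25.0 mM |  |
| spring | 250 mM | 1500 mM | 25.0 mM |  |
| dawn | 250 mM | 500 mM | 50.0 mM |  |
| noon | 750 mM | 500 mM | 8.30 mM | 42 min |

- midnight run (time / min: [starting material] / mM): 8.4: 218.1; 17: 193.4; 25: 171.2; 34: 151.1; 42: 137.5
- dusk run (time / min: [starting material] / mM): 8.4: 108.4; 17: 90.6; 25: 77.5; 34: 65.2; 42: 57.8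
- spring run (time / min: [starting material] / mM): 8.4: 236.5; 17: 225.7; 25: 215.0; 34: 201.9; 42: 193.4
- dawn run (time / min: [starting material] / mM): 8.4: 190.4; 17: 144.3; 25: 112.3; 34: 88.2; 42: 74.5

(readings scatter by 1 mM)

- Overall: starting material + partner -> target, with free catalyst as catalyst.
- Constant volume, constant temperature.
- Bound and free are read together.
- An order is taken over about fifteen percent of the charge, up and down.

- reaction order in [partner] at the outset, round the charge of the midnight run, defined at two percent of the starting material turned into target
- reaction order in [free catalyst] at the outset, round the charge of the midnight run, defined at two percent of the starting material turned into target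
- the dusk run starts with 120 mM less of starting material and of partner than the midnight run, and with no target. Compared where both hold the same amount of starting material, once fifteen percent of what the dusk run was charged with has turned into target, is the dusk run faster, slower or alike (within a tenth)?
- starting material in the noon run at 42 min, as a share of the starting material charged

- Ledger of the midnight run: starting material is the limiting reagent, 250 mM against 500 mM of partner. The first entry is 31.9 mM turned by 8.4 min, and the books close at 42 min with 112.5 mM turned and 137.5 mM still in the flask.
- The last entry of that ledger, from 34 min to 42 min, is 13.6 mM, so the midnight turnover time there reads 14.7 min, about twice the first reading, with [starting material] down by a factor of 1.82.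
- The dawn run, with twice the catalyst, reads 7.05 min over its first window, close to the midnight value.
- The dusk run reads 9.72 min, longer than midnight. Against the smaller charge of starting material, that is a slope of 0.596, a reading that also carries the lower partner charge of the dusk run.
- Ledger of the noon run, my own reckoning: partner is now the shorter charge, so at most 500 mM can turn. The starting material charge is 3.00 times that of midnight, so the slope gives a turnover time of 3.42 min. Held over 42 min with 8.30 mM of catalyst, that turns 102 mM, and the books close with 86.4% left.
- The forecast gives −0.85 for the partner order, 0.95 for the catalyst order, a dusk run that is faster, and 83% left in the noon run, on the ground that “That points to target inhibition rather than catalyst death.” Its noon share stands below my reckoning.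
- The flask gives −0.57 for the partner order, 0.82 for the catalyst order, a dusk run that is faster, and 87.1% left in the noon run.

    free catalyst + starting material → catalyst-substrate complex (4.644 M⁻¹ min⁻¹)
    catalyst-substrate complex + partner → loaded catalyst (20.88 M⁻¹ min⁻¹)
    loaded catalyst → target + free catalyst (0.6780 min⁻¹)
    free catalyst + partner ⇌ idle catalyst-reagent complex, settled at all times (10.90 M⁻¹)
    free catalyst + target → spent catalyst + target (1.236 M⁻¹ min⁻¹)

- In the noon run 96.9 mM turned in 42 min, a mean turnover time of 3.60 min, shorter than the midnight 6.58 min, while [starting material] came down to 653 mM; at the noon charge, free and idle catalyst together waited 1.85 min per turn for starting material, longer than the 1.47 min of the loaded catalyst. In the dawn run the turnover time went from 7.05 min over the first window to 8.41 min up to a quarter of the charge and 9.22 min up to half, where at 23.1 min the flask held 125 mM of target.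

The readings come from a simulation for substances that don't exist.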